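Ask of each given number how far the answer would move if it were off, since west and north-east are to be told from three earlier runs.

| flask | electrophile | nucleophile | free base | protic impurity | remark | time |
|---|---|---|---|---|---|---|
| Friday's | 0.63 M | 0.756 M | 0.27 M | 0.189 M | run made earlier |  |
| Saturday's | 0.63 M | 0.756 M | 0.49 M | 0.189 M | run made earlier |  |
| Thursday's | 0.63 M | 0.756 M | 0.53 M | 0.189 M | run made earlier |  |
| west | 0.63 M | 0.756 M | 0.630 M | 0.189 M |  | 80 min |
| north-east | 0.63 M | 0.756 M | 0.320 M | 0.189 M |  | 80 min |

| run | time / min | electrophile / % | target / % |
|---|---|---|---|
| Friday's | 15.0 | 84 | 18 |
| Friday's | 30.0 | 75 | 22 |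
| Friday's | 40.0 | 77 | 25 |
| Friday's | 60.0 | 74 | 28 |
| Saturday's | 5.00 | 90 | 9 |
| Saturday's | 10.0 | 86 | 16 |
| Saturday's | 25.0 | 78 | 21 |
| Saturday's | 60.0 | 72 | 29 |
| Thursday's | 5.00 | 88 | 12 |
| Thursday's | 10.0 | 86 | 12 |
| Thursday's | 25.0 | 77 | 24 |
| Thursday's | 60.0 | 70 | 29 |

(scatter of a reading: 1.5 percentage points)

- part of the electrophile that has reacted at the end, west
- part of the electrophile that has reacted at the end, north-east
- what raising the concentration of free base from its lowest to its highest value here does to the part of the electrophile that has reacted (changes below 5 percentage points count as none) (it rises / no change / it falls)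



c(free base) may be off by a long way: from 0.27 M to 0.53 M the target at 60.0 min reads 28% and 29%, a step smaller than the scatter of 1.5 percentage points. Time matters little too: Friday's run gains 3 points over its last 20.0 min, and the 20.0 min still to come should bring less, so we add half of that gain to the mean last reading and get 30.2% for both flasks.

c(nucleophile) is the number to know well. In these readings the rate of making target falls by a factor of about 12.0 while 74% of the electrophile remains, so we take the partner to be what fades. Dividing the target made by the nucleophile charged takes time out of the reckoning and leaves the yield on nucleophile, 0.251, a figure for this charge at the end of the run and not a constant. West and north-east carry the nucleophile charge of the runs, so we use it for them unchanged.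

The forecast gives 31% (28% to 36%) for west, 30.5% (28% to 34%) for north-east and no change, slightly above our figure and on another ground, that “the impurity caps conversion stoichiometrically”.

    electrophile + nucleophile ⇌ acid set free + target (K = 3.20, k = 6.40 × 10⁻⁴ /M/s)
    nucleophile + acid set free ⇌ protonated nucleophile, settled at all times (K = 30.0 /M)
    acid set free + free base ⇌ salt of the base, settled at all times (K = 23000 /M)
    nucleophile + protic impurity → quenched reagent (k = 0.0180 /M/s)
    2 nucleophile → self-condensation product (k = 0.00130 /M/s)

West and north-east both give 30.4%, and raising the free base from its lowest to its highest value here brings no change, a difference of 0 points, while at 80.0 min each flask keeps 3.58% of its nucleophile. Reckoned back, west's result is 0.253 target per nucleophile charged, against our 0.251.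

In the neighbour flask, west with 3.0 M of nucleophile, 0.251 gives 120% of the electrophile, more than was charged. The computed flask gives 52.8%, which is 0.111 per nucleophile charged, with 1.22 M of self-condensation product.

(The numbers in the tables were generated by integration with constants of no real substance; the scatter is artificial.)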